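**Plan** (ring numbered as cyclohexa-2,5-dien-1-one: C1 = C=O, C2 bears the propenyl group, C4 = quaternary C(OMe), C5 bears OMe)

- Cuts, in retrosynthetic order: (1) the ring bond C1–C2 together with the O–CH3 bond at C4; (2) the C1–O and C5=C6 bonds of the lactone this reveals; (3) the C4–C3 carbinol–alkyne bond; (4) the ArCH=C(CH3) bond.
- Enabling feature: C4 carries an oxygen and C5(OMe)=C6H–C1(=O) is a vinylogous ester. The unit O–C4–C5=C6–C1 can therefore be held as a 4-methoxyfuran-2(5H)-one (tetronate) ring. This ring locks C5=C6 cis, keeps C1 at the acyl level and makes the C4 oxygen the leaving group when a C2 carbanion attacks C1.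
- Forward order: condensation and esterification give the α-keto ester; asymmetric alkynylation joins the enyne chain; trans-hydrosilylation and iododesilylation give the (Z)-alkenyl iodide; Ph3P=C=C=O builds the five-membered tetronate; iodine–lithium exchange then exchanges this lactone for the six-membered dienone ring, and the freed alkoxide is methylated.
- Stereochemistry: the only stereocentre (C4) is set in the catalytic asymmetric alkynylation (step 3) and none of its four bonds is broken afterwards. Both side-chain alkenes are E, one from the thermodynamically controlled condensation and one from the (E)-enyne.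

Key step: step 7

Remark: (E)-pent-3-en-1-yne (6) is taken as a purchasable, volatile enyne; in step 3 the antipode of the amino alcohol ligand is the one that delivers (R)-7, and the descriptor change from R (7) to S (8 onward) reflects only the CIP ranking at the carbinol carbon, not an inversion.

Step 1
Reactants: 1 3,4-dimethoxybenzaldehyde; 2 2-oxobutanoic acid
Product: 4 (E)-4-(3,4-dimethoxyphenyl)-3-methyl-2-oxobut-3-enoic acid, via aldol adduct 3 (not isolated)
Conditions: KOH (2.2 equiv), MeOH/H2O, 0 °C → rt; then aq. HCl
Reagents that add atoms: none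
Why: Claisen–Schmidt-type crossed aldol condensation: only the keto acid can enolise (at its CH2) and the aryl aldehyde cannot, aldolate 3 loses water by E1cB elimination, and the conjugated trisubstituted alkene should form as the more stable E isomer (aryl trans to the acyl group).

Step 2
Reactants: 4 (E)-4-(3,4-dimethoxyphenyl)-3-methyl-2-oxobut-3-enoic acid
Product: 5 methyl (E)-4-(3,4-dimethoxyphenyl)-3-methyl-2-oxobut-3-enoate
Conditions: MeOH, H2SO4 (cat.), 50 °C
Reagents that add atoms: methanol, CO
Why: Fischer esterification of the carboxylic acid; the hindered conjugated keto group and the aryl ethers should be unaffected.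

Step 3
Reactants: 5 methyl (E)-4-(3,4-dimethoxyphenyl)-3-methyl-2-oxobut-3-enoate; 6 (E)-pent-3-en-1-yne
Product: 7 methyl (2R,5E)-2-[(E)-1-(3,4-dimethoxyphenyl)prop-1-en-2-yl]-2-hydroxyhept-5-en-3-ynoate
Conditions: Zn(OTf)2 (20 mol %), Et3N (30 mol %), 2-(dimethylamino)-1-(4-nitrophenyl)-3-(tert-butyldimethylsilyloxy)propan-1-ol (22 mol %, antipode giving (R)-7), toluene, 50 °C, closed vessel
Reagents that add atoms: none
Why: Catalytic asymmetric alkynylation of an α-keto ester (zinc triflate/amine/amino alcohol): the alkyne C–H adds across the activated, chelating keto group in the 1,2-sense, and the zinc-bound chiral amino alcohol differentiates the two faces (ester versus branched alkenyl substituent), which sets the quaternary carbinol centre as (R).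

Step 4
Reactants: 7 methyl (2R,5E)-2-[(E)-1-(3,4-dimethoxyphenyl)prop-1-en-2-yl]-2-hydroxyhept-5-en-3-ynoate
Product: 8 methyl (2S,3Z,5E)-2-[(E)-1-(3,4-dimethoxyphenyl)prop-1-en-2-yl]-2-hydroxy-4-(triethylsilyl)hepta-3,5-dienoate
Conditions: Et3SiH (1.2 equiv), [Cp*Ru(MeCN)3]PF6 (3 mol %), CH2Cl2, 0 °C → rt
Reagents that add atoms: triethylsilane, CC[SiH](CC)CC
Why: Ruthenium-catalysed trans-hydrosilylation of a propargylic alcohol: H and Si add anti across the alkyne and silicon goes to the alkyne carbon remote from the hindered carbinol, which should give the (Z)-vinylsilane with silicon cis to the carbinol carbon while the ester and the alkenes stay untouched; the stereocentre is not involved.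

Step 5
Reactants: 8 methyl (2S,3Z,5E)-2-[(E)-1-(3,4-dimethoxyphenyl)prop-1-en-2-yl]-2-hydroxy-4-(triethylsilyl)hepta-3,5-dienoate
Product: 9 methyl (2S,3Z,5E)-2-[(E)-1-(3,4-dimethoxyphenyl)prop-1-en-2-yl]-2-hydroxy-4-iodohepta-3,5-dienoate
Conditions: N-iodosuccinimide (1.05 equiv), 2,6-lutidine, (CF3)2CHOH, 0 °C, dark
Reagents that add atoms: N-iodosuccinimide, O=C1CCC(=O)N1I
Why: Ipso-iododesilylation of a vinylsilane: iodonium attack at the silicon-bearing carbon gives a β-silyl-stabilised cation that should lose silicon faster than it rotates in the ionising, non-nucleophilic fluoro alcohol, so iodine should replace silicon with retention (iodine cis to the carbinol carbon).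

Step 6
Reactants: 9 methyl (2S,3Z,5E)-2-[(E)-1-(3,4-dimethoxyphenyl)prop-1-en-2-yl]-2-hydroxy-4-iodohepta-3,5-dienoate; 10 ketenylidenetriphenylphosphorane
Product: 12 (5S)-5-[(E)-1-(3,4-dimethoxyphenyl)prop-1-en-2-yl]-5-[(1Z,3E)-2-iodopenta-1,3-dien-1-yl]-4-methoxyfuran-2(5H)-one, via acyl ylide 11 (not isolated)
Conditions: Ph3P=C=C=O (1.3 equiv), PhCO2H (cat.), toluene, 110 °C
Reagents that add atoms: none
Why: Domino addition–intramolecular Wittig olefination: the tertiary O–H adds across the cumulated ylide to give acyl ylide 11, whose ylide carbon olefinates the neighbouring ester carbonyl, so the ester methoxy group becomes the ring 4-methoxy group and the new C=C is necessarily cis inside the five-membered lactone; the stereocentre keeps its four bonds.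

Step 7
Reactants: 12 (5S)-5-[(E)-1-(3,4-dimethoxyphenyl)prop-1-en-2-yl]-5-[(1Z,3E)-2-iodopenta-1,3-dien-1-yl]-4-methoxyfuran-2(5H)-one
Product: 16 (4S)-4-[(E)-1-(3,4-dimethoxyphenyl)prop-1-en-2-yl]-4,5-dimethoxy-2-[(E)-prop-1-en-1-yl]cyclohexa-2,5-dien-1-one, via alkenyllithium 13 (not isolated), via oxa-bridged alkoxide 14 (not isolated), via lithium dienone alkoxide 15 (not isolated)
Conditions: t-BuLi (2.1 equiv), THF/Et2O, −100 °C, 0.01 M, then warm to −40 °C; then MeI (5 equiv), DMPU, −40 °C → rt
Reagents that add atoms: iodomethane, CI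
Why: Proposed new method: iodine–lithium exchange at the (Z)-alkenyl iodide, which at −100 °C should outrun any attack of t-BuLi on the lactone, gives alkenyllithium 13 whose carbanionic carbon is fixed cis to the oxygen-bearing quaternary carbon and therefore lies over the lactone carbonyl; it should add there to give the oxa-bridged tetrahedral alkoxide 14, which collapses by cleavage of the ring C–O bond to the dienone alkoxide 15, and MeI then caps this tertiary alkoxide as the methyl ether. The net event is an anionic 1,4 O→C acyl shift in which the migrating acyl carbon stays tied to the carbinol carbon through the cis C=C(OMe) unit, so a five-membered lactone is exchanged for the six-membered carbocycle; the closest known reaction types are the anionic Fries and homo-Fries acyl migrations and the Parham cyclisation of organolithiums onto esters. The six-membered ring closes in the 6-exo-trig mode at the carbonyl carbon (5-exo-trig with respect to the transient oxygen bridge), and the strain of the bicyclic adduct is paid for by the conversion of C–Li into O–Li and released at once on C–O cleavage. No stereocentre is formed: the quaternary carbon keeps its four bonds throughout (its oxygen only changes partner from acyl to lithium to methyl), so the (S) configuration of 12 is carried into 16, and the ring alkene geometries are fixed by the ring. The selectivity required is intramolecular 1,2-addition ahead of proton transfer from the acidic vinylic C–H of the tetronate and ahead of intermolecular addition; the rigid cis-alkenyl tether holds the carbanion above the carbonyl carbon and away from that in-plane C–H, and low temperature with high dilution disfavours the bimolecular paths. The positions of the ring methoxy group and the carbonyl are inherited from the tetronate, so no enol-ether regiochemistry or geometry is left to control.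

**Compound list**

1 | 3,4-dimethoxybenzaldehyde | COc1ccc(C=O)cc1OC | starting material
2 | 2-oxobutanoic acid | CCC(=O)C(=O)O | starting material
3 | potassium 4-(3,4-dimethoxyphenyl)-4-hydroxy-3-methyl-2-oxobutanoate (aldol adduct, mixture of diastereomers, not isolated) | [K+].[O-]C(=O)C(=O)C(C)C(O)c1ccc(OC)c(OC)c1 | intermediate
4 | (E)-4-(3,4-dimethoxyphenyl)-3-methyl-2-oxobut-3-enoic acid | OC(=O)C(=O)/C(C)=C/c1ccc(OC)c(OC)c1 | intermediate
5 | methyl (E)-4-(3,4-dimethoxyphenyl)-3-methyl-2-oxobut-3-enoate | COC(=O)C(=O)/C(C)=C/c1ccc(OC)c(OC)c1 | intermediate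
6 | (E)-pent-3-en-1-yne | C/C=C/C#C | starting material
7 | methyl (2R,5E)-2-[(E)-1-(3,4-dimethoxyphenyl)prop-1-en-2-yl]-2-hydroxyhept-5-en-3-ynoate | C/C=C/C#C[C@](O)(/C(C)=C/c1ccc(OC)c(OC)c1)C(=O)OC | intermediate
8 | methyl (2S,3Z,5E)-2-[(E)-1-(3,4-dimethoxyphenyl)prop-1-en-2-yl]-2-hydroxy-4-(triethylsilyl)hepta-3,5-dienoate (silicon cis to the carbinol carbon) | C/C=C/C([Si](CC)(CC)CC)=C/[C@](O)(/C(C)=C/c1ccc(OC)c(OC)c1)C(=O)OC | intermediate
9 | methyl (2S,3Z,5E)-2-[(E)-1-(3,4-dimethoxyphenyl)prop-1-en-2-yl]-2-hydroxy-4-iodohepta-3,5-dienoate (iodine cis to the carbinol carbon) | C/C=C/C(I)=C/[C@](O)(/C(C)=C/c1ccc(OC)c(OC)c1)C(=O)OC | intermediate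
10 | ketenylidenetriphenylphosphorane, Ph3P=C=C=O | O=C=C=P(c1ccccc1)(c1ccccc1)c1ccccc1 | starting material
11 | methyl (2S,3Z,5E)-2-[(E)-1-(3,4-dimethoxyphenyl)prop-1-en-2-yl]-4-iodo-2-[(triphenylphosphoranylidene)acetoxy]hepta-3,5-dienoate (acyl ylide, not isolated) | C/C=C/C(I)=C/[C@](OC(=O)C=P(c1ccccc1)(c1ccccc1)c1ccccc1)(/C(C)=C/c2ccc(OC)c(OC)c2)C(=O)OC | intermediate
12 | (5S)-5-[(E)-1-(3,4-dimethoxyphenyl)prop-1-en-2-yl]-5-[(1Z,3E)-2-iodopenta-1,3-dien-1-yl]-4-methoxyfuran-2(5H)-one | C/C=C/C(I)=C/[C@@]1(/C(C)=C/c2ccc(OC)c(OC)c2)OC(=O)C=C1OC | intermediate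
13 | (5S)-5-[(E)-1-(3,4-dimethoxyphenyl)prop-1-en-2-yl]-5-[(1E,3E)-2-lithiopenta-1,3-dien-1-yl]-4-methoxyfuran-2(5H)-one (lithium cis to the quaternary carbon, not isolated) | C/C=C/C([Li])=C/[C@@]1(/C(C)=C/c2ccc(OC)c(OC)c2)OC(=O)C=C1OC | intermediate
14 | lithium 4-[(E)-1-(3,4-dimethoxyphenyl)prop-1-en-2-yl]-5-methoxy-2-[(E)-prop-1-en-1-yl]-7-oxabicyclo[2.2.1]hepta-2,5-dien-1-olate (C4 configured as in 12, C1 fixed by the oxygen bridge, not isolated) | [Li+].C/C=C/C1=C[C@@]2(/C(C)=C/c3ccc(OC)c(OC)c3)O[C@]1([O-])C=C2OC | intermediate
15 | lithium (1S)-1-[(E)-1-(3,4-dimethoxyphenyl)prop-1-en-2-yl]-2-methoxy-4-oxo-5-[(E)-prop-1-en-1-yl]cyclohexa-2,5-dien-1-olate (not isolated) | [Li+].C/C=C/C1=C[C@]([O-])(/C(C)=C/c2ccc(OC)c(OC)c2)C(OC)=CC1=O | intermediate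
16 | (4S)-4-[(E)-1-(3,4-dimethoxyphenyl)prop-1-en-2-yl]-4,5-dimethoxy-2-[(E)-prop-1-en-1-yl]cyclohexa-2,5-dien-1-one | C/C=C/C1=C[C@](OC)(/C(C)=C/c2ccc(OC)c(OC)c2)C(OC)=CC1=O | target

**Totals**

Total step count: 7. Longest linear sequence: 7 steps (1 and 2 to 16).

**Steps most likely to fail**

Step 7 (proposed ring switch). What may go wrong:
- the alkenyllithium may be quenched by proton transfer from the tetronate C–H;
- t-BuLi may attack the lactone before exchange;
- addition through the strained bicyclic transition state may be too slow, so that intermolecular reactions take over on warming;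
- the hindered lithium alkoxide may be methylated incompletely.

Step 5 (iododesilylation). What may go wrong:
- electrophilic iodine may attack the electron-rich dimethoxyarene or the terminal alkene of the silyl diene instead of the silicon-bearing carbon;
- the alkene geometry may erode through a long-lived cation.

Fallback setting out from 7 (it replaces steps 4 and 5) and returning at 9:
- Hydroxyl-directed trans-hydroalumination with excess NaAlH2(OCH2CH2OMe)2 (THF, 0 °C → rt) reduces the ester at the same time. Iodination of the cyclic alkenylalanate with I2 at −78 °C should give the (Z)-iodo diol F1, with iodine cis to the carbinol carbon.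
- Selective oxidation of the primary alcohol (TEMPO, PhI(OAc)2, CH2Cl2) should give the α-hydroxy aldehyde F2.
- Pinnick oxidation (NaClO2, NaH2PO4, 2-methylbut-2-ene, t-BuOH/H2O) should give the α-hydroxy acid F3.
- Esterification with Me3SiCHN2 in toluene/MeOH returns 9.

Step 3 (asymmetric alkynylation). What may go wrong:
- facial discrimination at the hindered, doubly unsaturated keto group may be insufficient;
- the addition may be sluggish with the volatile enyne.

Fallback setting out from 5 and returning at 7:
- The lithium acetylide of 6 (n-BuLi, THF, −78 °C, CeCl3 to suppress side reactions) is added to the keto group of 5 without a chiral controller to give the racemic hydroxy ester F4.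
- The enantiomers are separated by preparative chromatography on a chiral stationary phase, and the (R)-enantiomer is 7.

**Further compounds**

F1 | step 5 | (2S,3Z,5E)-2-[(E)-1-(3,4-dimethoxyphenyl)prop-1-en-2-yl]-4-iodohepta-3,5-diene-1,2-diol | C/C=C/C(I)=C/[C@](O)(/C(C)=C/c1ccc(OC)c(OC)c1)CO
F2 | step 5 | (2S,3Z,5E)-2-[(E)-1-(3,4-dimethoxyphenyl)prop-1-en-2-yl]-2-hydroxy-4-iodohepta-3,5-dienal | C/C=C/C(I)=C/[C@](O)(/C(C)=C/c1ccc(OC)c(OC)c1)C=O
F3 | step 5 | (2S,3Z,5E)-2-[(E)-1-(3,4-dimethoxyphenyl)prop-1-en-2-yl]-2-hydroxy-4-iodohepta-3,5-dienoic acid | C/C=C/C(I)=C/[C@](O)(/C(C)=C/c1ccc(OC)c(OC)c1)C(=O)O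
F4 | step 3 | methyl (2RS,5E)-2-[(E)-1-(3,4-dimethoxyphenyl)prop-1-en-2-yl]-2-hydroxyhept-5-en-3-ynoate (racemate) | C/C=C/C#CC(O)(/C(C)=C/c1ccc(OC)c(OC)c1)C(=O)OC
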